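**Plan**

- Retrosynthetic cuts, in order: the C4–prenyl bond at the quaternary carbon of ring C (the cyclohexadienone); both C–CH2 bonds of the methylene bridge between ring C and C8 of the chromene; the C6–acyl bond of the chromene; last, in one stroke, the two bonds that tie benzene ring A to the pyran unit, C4–C4a and O1–C8a.
- Enabling feature: O1 and C4 of pyran ring B sit on neighbouring ring A carbons C8a and C4a, and C4a is flanked by the oxygen-bearing C5. An aryne across C4a/C8a, polarised by the C5 alkoxy group, therefore takes up the C=O of 3-methylbut-2-enal (O to C8a, C to C4a), and the O1–C2(Me)2–C3=C4 chain then closes ring B by 4π opening and oxa-6π closure.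
- Forward order: phloroglucinol → ortho-silylaryl triflate → aryne/enal cascade (ring B onto ring A) → C6 acylation between the two MOM ethers → deprotection → methylene bridge to an aromatic C-methyl acylphloroglucinol (the future ring C) → dearomative prenylation turns that ring into ring C.
- Stereochemistry: the only stereocentre, the (R)-configured quaternary C4 of ring C, is set in the last step by the chiral palladium catalyst (asymmetric allylic dearomatisation).

Key step: step 5

Remark: the sense of induction of the chiral ligand at this prochiral ring carbon cannot be read from a simple model, so whichever ligand antipode delivers the (R)-product is taken; ring C is drawn in the tautomeric form of the target structure.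

**Route**

Step 1
Reactants: 1 phloroglucinol (benzene-1,3,5-triol)
Product: 2 3,5-bis(methoxymethoxy)phenol
Conditions: NaH (2.0 equiv), MOMCl (2.0 equiv), DMF, 0 °C → rt; chromatographic separation
Reagents that add atoms: chloromethyl methyl ether (MOMCl) COCCl
Why: Williamson-type O-alkylation of the symmetric triphenol with two equivalents of MOMCl should give a statistical mixture from which the bis-ether is separated, the three hydroxyl groups being equivalent so that only the degree of alkylation, not the regiochemistry, is at issue.

Step 2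
Reactants: 2 3,5-bis(methoxymethoxy)phenol
Product: 3 3,5-bis(methoxymethoxy)phenyl N-isopropylcarbamate
Conditions: i-PrNCO (1.2 equiv), Et3N (0.2 equiv), CH2Cl2, rt
Reagents that add atoms: isopropyl isocyanate CC(C)N=C=O
Why: Base-catalysed addition of the phenol to the isocyanate (carbamoylation) should give the N-isopropyl carbamate, a strong and later easily removed directing group for ortho-metalation.

Step 3
Reactants: 3 3,5-bis(methoxymethoxy)phenyl N-isopropylcarbamate
Product: 7 3,5-bis(methoxymethoxy)-2-(trimethylsilyl)phenyl N-isopropylcarbamate, via N-silyl carbamate 4 (not isolated), via aryllithium 5 (not isolated), via N,C-bis-silyl carbamate 6 (not isolated)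
Conditions: TMSOTf (1.1 equiv), TMEDA (1.1 equiv), Et2O, rt, 10 min; then TMEDA (2 equiv), n-BuLi (2.1 equiv), −78 °C, 1 h; TMSCl, −78 °C → rt; aq. NH4Cl
Reagents that add atoms: chlorotrimethylsilane C[Si](C)(C)Cl; trimethylsilyl trifluoromethanesulfonate C[Si](C)(C)OS(=O)(=O)C(F)(F)F (N-silyl group of 4, 5 and 6 only); n-butyllithium [Li]CCCC (lithium of 5 only)
Why: In situ N-silylation makes the carbamate a tertiary one that directs ortho-lithiation (directed ortho-metalation) to C2, the position flanked by the carbamate and a MOM ether and equivalent to C6, and the aryllithium is silylated by TMSCl while the N-silyl group is lost on aqueous work-up, the aryl MOM ethers being expected to survive the brief contact with amine-buffered TMSOTf as they do in silyl triflate/amine silylations.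

Step 4
Reactants: 7 3,5-bis(methoxymethoxy)-2-(trimethylsilyl)phenyl N-isopropylcarbamate
Product: 9 3,5-bis(methoxymethoxy)-2-(trimethylsilyl)phenyl trifluoromethanesulfonate, via silylphenol 8 (not isolated)
Conditions: Et2NH (1.3 equiv), DBU (1.5 equiv), MeCN, 40 °C; then PhNTf2 (1.5 equiv), rt
Reagents that add atoms: N-phenylbis(trifluoromethanesulfonimide) (PhNTf2) O=S(=O)(N(c1ccccc1)S(=O)(=O)C(F)(F)F)C(F)(F)F
Why: DBU-induced E1cB cleavage of the N–H carbamate to the phenoxide and isopropyl isocyanate (scavenged by Et2NH as a urea), followed by O-sulfonylation with PhNTf2 in the same flask, should give the ortho-silylaryl triflate that serves as the aryne precursor.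

Step 5
Reactants: 9 3,5-bis(methoxymethoxy)-2-(trimethylsilyl)phenyl trifluoromethanesulfonate; 10 3-methylbut-2-enal
Product: 14 5,7-bis(methoxymethoxy)-2,2-dimethyl-2H-chromene, via aryne 11 (not isolated), via benzoxete 12 (not isolated), via ortho-quinone methide 13 (not isolated)
Conditions: CsF (3 equiv), 10 (5 equiv), MeCN, rt → 50 °C, slow addition of 9
Reagents that add atoms: none
Why: Fluoride attack at silicon in 9 triggers 1,2-elimination of triflate to aryne 11, whose C4a/C8a triple bond is polarised by the flanking C5 methoxymethoxy group, so that the carbonyl oxygen of 10 adds to C8a (distal to the alkoxy group) and the aryl anion left at C4a closes on the oxocarbenium carbon, forming the aryl–O and aryl–C bonds in a stepwise formal [2+2] cycloaddition (benzoxete 12). Thermal 4π electrocyclic opening of 12 gives ortho-quinone methide 13, and oxa-6π electrocyclisation of its O=C–C=CH–CH=CMe2 array closes the pyran ring and restores the benzene ring. The closest known reaction type is the fluoride-induced reaction of arynes with α,β-unsaturated aldehydes to give 2H-chromenes (insertion of an aryne into a C=O π bond). Ring closures: the transient four-membered oxete by polar stepwise [2+2], the pyran by thermal disrotatory oxa-6π electrocyclisation; no stereocentre is formed, since C2 carries two methyl groups. The step needs regioselective O-attack on the aryne, secured by the inductive and distortion effect of the 3-alkoxy substituent, and chemoselectivity over the ene reaction with the methyl groups of 10 and over capture of 13 by a second aryne, secured by excess 10, slow aryne release and the fast intramolecular 6π closure.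

Step 6
Reactants: 14 5,7-bis(methoxymethoxy)-2,2-dimethyl-2H-chromene; 15 N-methoxy-N-methylisobutyramide (N-methoxy-N,2-dimethylpropanamide)
Product: 17 1-[5,7-bis(methoxymethoxy)-2,2-dimethyl-2H-chromen-6-yl]-2-methylpropan-1-one, via aryllithium 16 (not isolated)
Conditions: n-BuLi (1.2 equiv), TMEDA, THF, 0 °C, 1 h; then 15 (1.5 equiv), −78 °C → rt; aq. NH4Cl
Reagents that add atoms: n-butyllithium [Li]CCCC (lithium of 16 only)
Why: Directed ortho-metalation should occur at C6, the only position flanked by two chelating MOM ethers, and acylation of the aryllithium by the N-methoxy-N-methylamide stops at the ketone through the stable chelated tetrahedral intermediate (Weinreb ketone synthesis).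

Step 7
Reactants: 17 1-[5,7-bis(methoxymethoxy)-2,2-dimethyl-2H-chromen-6-yl]-2-methylpropan-1-one
Product: 18 1-(5,7-dihydroxy-2,2-dimethyl-2H-chromen-6-yl)-2-methylpropan-1-one
Conditions: conc. HCl (cat.), MeOH, 40 °C
Reagents that add atoms: none
Why: Acid-catalysed acetal methanolysis of the two MOM ethers, assisted by the ortho carbonyl group, should free both phenols under conditions mild enough for the 2,2-dimethylchromene, whose ring is deactivated towards protonation by the acyl group.

Step 8
Reactants: 19 2-methylbenzene-1,3,5-triol (2,4,6-trihydroxytoluene); 20 isobutyryl chloride (2-methylpropanoyl chloride)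
Product: 21 1-(2,4,6-trihydroxy-3-methylphenyl)-2-methylpropan-1-one
Conditions: AlCl3 (4 equiv), PhNO2, rt → 60 °C; then ice/aq. HCl
Reagents that add atoms: none
Why: Friedel–Crafts C-acylation of the electron-rich triphenol (directly or through O-acylation and Fries rearrangement) should give the acylphloroglucinol, the two free ring positions of 19 being equivalent.

Step 9
Reactants: 21 1-(2,4,6-trihydroxy-3-methylphenyl)-2-methylpropan-1-one; 22 N,N-dimethylmethyleneiminium iodide (Eschenmoser's salt)
Product: 23 1-{3-[(dimethylamino)methyl]-2,4,6-trihydroxy-5-methylphenyl}-2-methylpropan-1-one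
Conditions: 22 (1.05 equiv), MeCN, 0 °C → rt; then aq. NaHCO3
Reagents that add atoms: none
Why: Mannich aminomethylation by the preformed iminium salt should take place at the only unsubstituted ring carbon of the highly nucleophilic acylphloroglucinol.

Step 10
Reactants: 18 1-(5,7-dihydroxy-2,2-dimethyl-2H-chromen-6-yl)-2-methylpropan-1-one; 23 1-{3-[(dimethylamino)methyl]-2,4,6-trihydroxy-5-methylphenyl}-2-methylpropan-1-one
Product: 25 1-{3-[(5,7-dihydroxy-2,2-dimethyl-6-(2-methylpropanoyl)-2H-chromen-8-yl)methyl]-2,4,6-trihydroxy-5-methylphenyl}-2-methylpropan-1-one, via ortho-quinone methide 24 (not isolated)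
Conditions: 1,4-dioxane, 90 °C, N2, slight excess of 18
Reagents that add atoms: none
Why: Thermal loss of dimethylamine from the phenolic Mannich base gives ortho-quinone methide 24, which is captured by the only free nucleophilic ring carbon (C8) of chromene 18 in a Friedel–Crafts-type conjugate addition, the standard way to unsymmetrical methylene-bridged acylphloroglucinols.

Step 11
Reactants: 26 3-methylbut-2-en-1-ol (prenol)
Product: 27 tert-butyl 3-methylbut-2-en-1-yl carbonate
Conditions: Boc2O (1.2 equiv), n-Bu4NHSO4 (5 mol%), 30% aq. NaOH, CH2Cl2, 0 °C → rt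
Reagents that add atoms: di-tert-butyl dicarbonate CC(C)(C)OC(=O)OC(=O)OC(C)(C)C
Why: Phase-transfer O-acylation of the primary allylic alcohol by Boc2O should give the mixed carbonate, a self-activating electrophile for the allylic alkylation that releases its own base.

Step 12
Reactants: 25 1-{3-[(5,7-dihydroxy-2,2-dimethyl-6-(2-methylpropanoyl)-2H-chromen-8-yl)methyl]-2,4,6-trihydroxy-5-methylphenyl}-2-methylpropan-1-one; 27 tert-butyl 3-methylbut-2-en-1-yl carbonate
Product: 28 (4R)-6-{[5,7-dihydroxy-2,2-dimethyl-6-(2-methylpropanoyl)-2H-chromen-8-yl]methyl}-3,5-dihydroxy-4-methyl-4-(3-methylbut-2-en-1-yl)-2-(2-methylpropanoyl)cyclohexa-2,5-dien-1-one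
Conditions: Pd2(dba)3·CHCl3 (2.5 mol%), trans-N,N'-bis[2-(diphenylphosphino)benzoyl]cyclohexane-1,2-diamine (DACH-phenyl ligand, 7.5 mol%, as the single enantiomer selected for the (4R)-product), 27 (1.1 equiv), degassed THF, 0 °C → rt; dilute aqueous acid work-up
Reagents that add atoms: none
Why: Tsuji–Trost asymmetric allylic alkylation run as a catalytic asymmetric dearomatisation: zerovalent palladium ionises 27 to a cationic η3-prenyl complex of divalent palladium, [(η3-C5H9)Pd(ligand)]+, and tert-butoxide, which deprotonates the trihydroxy ring of 25, and the phenolate should attack through its methyl-bearing carbon (the only carbon of that ring with a small substituent, O-prenyl ethers being re-ionised by the catalyst) at the unsubstituted allyl terminus, while the chiral pocket of the ligand distinguishes the two faces of this prochiral carbon, whose flanks differ as acyl-bearing and benzyl-bearing, and so sets the (R)-configured quaternary stereocentre.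

**Compound list**

1 | phloroglucinol (benzene-1,3,5-triol) | Oc1cc(O)cc(O)c1 | starting material
2 | 3,5-bis(methoxymethoxy)phenol | COCOc1cc(O)cc(OCOC)c1 | intermediate
3 | 3,5-bis(methoxymethoxy)phenyl N-isopropylcarbamate | COCOc1cc(OCOC)cc(OC(=O)NC(C)C)c1 | intermediate
4 | 3,5-bis(methoxymethoxy)phenyl N-isopropyl-N-(trimethylsilyl)carbamate (not isolated) | COCOc1cc(OCOC)cc(OC(=O)N(C(C)C)[Si](C)(C)C)c1 | intermediate
5 | 2-lithio-3,5-bis(methoxymethoxy)phenyl N-isopropyl-N-(trimethylsilyl)carbamate (not isolated) | COCOc1cc(OCOC)c([Li])c(OC(=O)N(C(C)C)[Si](C)(C)C)c1 | intermediate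
6 | 3,5-bis(methoxymethoxy)-2-(trimethylsilyl)phenyl N-isopropyl-N-(trimethylsilyl)carbamate (not isolated) | COCOc1cc(OCOC)c([Si](C)(C)C)c(OC(=O)N(C(C)C)[Si](C)(C)C)c1 | intermediate
7 | 3,5-bis(methoxymethoxy)-2-(trimethylsilyl)phenyl N-isopropylcarbamate | COCOc1cc(OCOC)c([Si](C)(C)C)c(OC(=O)NC(C)C)c1 | intermediate
8 | 3,5-bis(methoxymethoxy)-2-(trimethylsilyl)phenol (not isolated) | COCOc1cc(OCOC)c([Si](C)(C)C)c(O)c1 | intermediate
9 | 3,5-bis(methoxymethoxy)-2-(trimethylsilyl)phenyl trifluoromethanesulfonate | COCOc1cc(OCOC)c([Si](C)(C)C)c(OS(=O)(=O)C(F)(F)F)c1 | intermediate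
10 | 3-methylbut-2-enal | CC(C)=CC=O | starting material
11 | 3,5-bis(methoxymethoxy)benzyne (1,2-didehydro-3,5-bis(methoxymethoxy)benzene; not isolated) | COCOC1=CC#CC(OCOC)=C1 | intermediate
12 | 3,5-bis(methoxymethoxy)-2-(2-methylprop-1-en-1-yl)-2H-benzo[b]oxete (not isolated) | CC(C)=CC1Oc2cc(OCOC)cc(OCOC)c12 | intermediate
13 | 3,5-bis(methoxymethoxy)-6-(3-methylbut-2-en-1-ylidene)cyclohexa-2,4-dien-1-one (not isolated) | O=C1C=C(OCOC)C=C(OCOC)C1=CC=C(C)C | intermediate
14 | 5,7-bis(methoxymethoxy)-2,2-dimethyl-2H-chromene | COCOc1cc(OCOC)c2C=CC(C)(C)Oc2c1 | intermediate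
15 | N-methoxy-N-methylisobutyramide (N-methoxy-N,2-dimethylpropanamide) | CC(C)C(=O)N(C)OC | starting material
16 | 6-lithio-5,7-bis(methoxymethoxy)-2,2-dimethyl-2H-chromene (not isolated) | COCOc1cc2OC(C)(C)C=Cc2c(OCOC)c1[Li] | intermediate
17 | 1-[5,7-bis(methoxymethoxy)-2,2-dimethyl-2H-chromen-6-yl]-2-methylpropan-1-one | COCOc1cc2OC(C)(C)C=Cc2c(OCOC)c1C(=O)C(C)C | intermediate
18 | 1-(5,7-dihydroxy-2,2-dimethyl-2H-chromen-6-yl)-2-methylpropan-1-one | CC(C)C(=O)c1c(O)cc2OC(C)(C)C=Cc2c1O | intermediate
19 | 2-methylbenzene-1,3,5-triol (2,4,6-trihydroxytoluene) | Cc1c(O)cc(O)cc1O | starting material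
20 | isobutyryl chloride (2-methylpropanoyl chloride) | CC(C)C(Cl)=O | starting material
21 | 1-(2,4,6-trihydroxy-3-methylphenyl)-2-methylpropan-1-one | Cc1c(O)cc(O)c(C(=O)C(C)C)c1O | intermediate
22 | N,N-dimethylmethyleneiminium iodide (Eschenmoser's salt) | C=[N+](C)C.[I-] | starting material
23 | 1-{3-[(dimethylamino)methyl]-2,4,6-trihydroxy-5-methylphenyl}-2-methylpropan-1-one | CN(C)Cc1c(O)c(C)c(O)c(C(=O)C(C)C)c1O | intermediate
24 | 3,5-dihydroxy-4-methyl-6-methylidene-2-(2-methylpropanoyl)cyclohexa-2,4-dien-1-one (not isolated) | C=C1C(=O)C(C(=O)C(C)C)=C(O)C(C)=C1O | intermediate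
25 | 1-{3-[(5,7-dihydroxy-2,2-dimethyl-6-(2-methylpropanoyl)-2H-chromen-8-yl)methyl]-2,4,6-trihydroxy-5-methylphenyl}-2-methylpropan-1-one | Cc1c(O)c(Cc2c(O)c(C(=O)C(C)C)c(O)c3C=CC(C)(C)Oc23)c(O)c(C(=O)C(C)C)c1O | intermediate
26 | 3-methylbut-2-en-1-ol (prenol) | CC(C)=CCO | starting material
27 | tert-butyl 3-methylbut-2-en-1-yl carbonate | CC(C)=CCOC(=O)OC(C)(C)C | intermediate
28 | (4R)-6-{[5,7-dihydroxy-2,2-dimethyl-6-(2-methylpropanoyl)-2H-chromen-8-yl]methyl}-3,5-dihydroxy-4-methyl-4-(3-methylbut-2-en-1-yl)-2-(2-methylpropanoyl)cyclohexa-2,5-dien-1-one | CC(C)=CC[C@]1(C)C(O)=C(Cc2c(O)c(C(=O)C(C)C)c(O)c3c2OC(C)(C)C=C3)C(=O)C(C(=O)C(C)C)=C1O | target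

**Step count and risks**

Total step count: 12. Longest linear sequence: 9 steps (steps 1 to 7, 10 and 12); steps 8 and 9 and step 11 are side branches.

Steps most likely to fail:

Step 12. The chiral catalyst may discriminate the two faces of the prochiral ring carbon poorly, the allyl complex may attack a bridge-bearing ring carbon or an oxygen without return, or the alkoxide may induce exchange of the aryl groups across the methylene bridge. The fallback sets out from 21 and comes back to the route at 28; it dearomatises the ring before the bridge is made and takes the stereocentre from a resolution. Compound 21 is C-prenylated at its methyl-bearing carbon with 1-bromo-3-methylbut-2-ene and NaOMe in MeOH at 0 °C (the classical dearomative alkylation of C-methyl acylphloroglucinols) to give racemic 3,5-dihydroxy-4-methyl-4-(3-methylbut-2-en-1-yl)-2-(2-methylpropanoyl)cyclohexa-2,5-dien-1-one F1. Preparative chromatography on a chiral stationary phase should then give (4R)-3,5-dihydroxy-4-methyl-4-(3-methylbut-2-en-1-yl)-2-(2-methylpropanoyl)cyclohexa-2,5-dien-1-one F2. Aminomethylation of its free ring carbon with 22 gives (4R)-6-[(dimethylamino)methyl]-3,5-dihydroxy-4-methyl-4-(3-methylbut-2-en-1-yl)-2-(2-methylpropanoyl)cyclohexa-2,5-dien-1-one F3, and heating F3 with 18 in dioxane should deliver 28 with loss of dimethylamine.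

Step 5. The aryne may be diverted by an ene reaction with the allylic methyl groups of the enal, the enal may self-condense under fluoride, or the quinone methide may be intercepted by a second aryne before it cyclises. The fallback sets out from 2 and comes back at 14, and builds the pyran ring from the phenol side instead. Phenol 2 and 10 are condensed with ethylenediammonium diacetate in toluene at reflux: C-alkylation at an ortho carbon (the two are equivalent), dehydration to the same quinone methide 13, and oxa-6π closure. This fallback makes no compound outside the list (F0).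

Step 6. Deprotonation may occur at C8, between the pyran oxygen and one MOM ether, in competition with C6, or n-BuLi may add across the styrene-type C3=C4 bond. The fallback sets out from 14 and comes back at 18, and uses a removable blocking group. Lithiation at the more easily metalated C8 and quench with TMSCl give 5,7-bis(methoxymethoxy)-2,2-dimethyl-8-(trimethylsilyl)-2H-chromene F4. A second lithiation, now possible only between the two MOM ethers, and acylation with 15 give 1-[5,7-bis(methoxymethoxy)-2,2-dimethyl-8-(trimethylsilyl)-2H-chromen-6-yl]-2-methylpropan-1-one F5. HCl in MeOH then removes both MOM groups and, by ipso-protodesilylation of the electron-rich ring, the silyl group, to give 18.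

**Further compounds**

F1 | step 12 | racemic 3,5-dihydroxy-4-methyl-4-(3-methylbut-2-en-1-yl)-2-(2-methylpropanoyl)cyclohexa-2,5-dien-1-one | CC(C)=CCC1(C)C(O)=CC(=O)C(C(=O)C(C)C)=C1O
F2 | step 12 | (4R)-3,5-dihydroxy-4-methyl-4-(3-methylbut-2-en-1-yl)-2-(2-methylpropanoyl)cyclohexa-2,5-dien-1-one | CC(C)=CC[C@]1(C)C(O)=CC(=O)C(C(=O)C(C)C)=C1O
F3 | step 12 | (4R)-6-[(dimethylamino)methyl]-3,5-dihydroxy-4-methyl-4-(3-methylbut-2-en-1-yl)-2-(2-methylpropanoyl)cyclohexa-2,5-dien-1-one | CC(C)=CC[C@]1(C)C(O)=C(CN(C)C)C(=O)C(C(=O)C(C)C)=C1O
F0 | step 5 | none | none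
F4 | step 6 | 5,7-bis(methoxymethoxy)-2,2-dimethyl-8-(trimethylsilyl)-2H-chromene | COCOc1cc(OCOC)c2C=CC(C)(C)Oc2c1[Si](C)(C)C
F5 | step 6 | 1-[5,7-bis(methoxymethoxy)-2,2-dimethyl-8-(trimethylsilyl)-2H-chromen-6-yl]-2-methylpropan-1-one | COCOc1c(C(=O)C(C)C)c(OCOC)c2C=CC(C)(C)Oc2c1[Si](C)(C)C
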